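## Structural features

Prestegane A is a 3,4-dibenzyl-γ-butyrolactone. One five-membered lactone ring (O1, C2(=O), C3, C4, C5) carries a 3-hydroxy-4-methoxybenzyl group on C3 and a 3,4-dimethoxybenzyl (veratryl) group, attached through the benzylic carbon C7, on C4. C3 and C4 are adjacent stereocentres, both R, with the two benzyl groups trans on the ring. C3 lies alpha to the carbonyl and can be equilibrated, trans being the more stable arrangement, whereas C4 has only CH2 neighbours, cannot be epimerised and must receive its absolute configuration in a dedicated step. The two arenes differ by a single O-methyl group, so they have to arrive in separate building blocks, and the free phenol has to be masked while base and alkylating agents are in use. Fragile points are the lactone (hydroxide, strong nucleophiles), the phenol and the electron-rich rings (electrophilic oxidants, strong Lewis acids). The real difficulty is the remote, unfunctionalised stereocentre C4. The key step exploits the fact that C4 sits between the methylene groups C3 and C5: without O1, and with C5 bonded to C2, these two carbons are the enantiotopic alpha-positions of a mirror-symmetric 3-substituted cyclobutanone, so an oxygen insertion that tells them apart creates the lactone ring and C4 together.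

## Logic of the disconnections

**12 from 11.** Only the phenolic O–H bond is exchanged for an O–CH2Ph bond. The cut is placed there because the preceding C–C bond formation needs a strong amide base and a reactive benzylic halide; a free phenol in the electrophile would quench the one and be alkylated by the other. The skeleton is not simplified, but all phenoxide chemistry is removed from the earlier steps. The forward step has to take the benzyl group off without opening the lactone and without base at C3, which neutral hydrogenolysis offers.

**11 from 7 and 9.** The exocyclic bond between C3 and its benzylic carbon is cut. C3 is the only acidic carbon of the lactone, so it can be made nucleophilic (as 10) without ambiguity, and the fixed neighbour C4 is placed to direct the incoming group. The cut halves the molecule, removes one stereocentre and separates the two arenes, giving a convergent plan. The forward step must stop at monoalkylation and must deliver the electrophile to the face of 10 opposite the C4 substituent.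

**9 from 8.** A C–Br bond is traced back to C–OH. The bromide is too labile to store, whereas the alcohol is stable and already carries the benzyl ether. The forward step has to be mild enough not to cleave that ether.

**7 from 5.** The O1–C5 bond is cut, O1 is taken out and C5 is reconnected to C2. This converts the only non-equilibratable stereocentre into a prochiral carbon: 5 has a mirror plane through its carbonyl carbon and the substituted ring carbon and holds no stereochemistry. In exchange, the forward oxidation, which runs through 6, must insert oxygen on one side only, that is, distinguish two enantiotopic CH2 groups. No regiochemical choice exists, because both are primary and identical in constitution.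

**5 from 4.** Two C–H bonds alpha to the carbonyl are replaced by C–Cl. The reason is reactivity: an isolated terminal alkene does not add usefully to ketene itself but does to its dichloro derivative. The cost is one reductive step, which must spare the ketone.

**4 from 1 and 2.** Both ring bonds made in the cycloaddition are cut: the one from the carbonyl carbon to the terminal alkene carbon and the one from the CCl2 carbon to the internal alkene carbon. The two-carbon partner is 3, released from 2 in the flask. This leads to a bulk allylarene that already contains the veratryl unit and C7. The forward step must give this orientation, which the polarity of the ketene central carbon ensures, and must not attack the electron-rich ring.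

## Other disconnections considered

**Alternative 1:** The cut runs through the veratryl ring. Two C–C bonds of the future arene are broken, so the ring derives from the diene 2,3-dimethoxybuta-1,3-diene A2 and the alkyne of the ynone A1, in which C7 is a ketone carbon on C4 of the finished lactone.

- Forward key step: a thermal, normal-electron-demand [4+2] addition gives the 1,4-cyclohexadiene A3. Dehydrogenation (for example with DDQ) would give the aryl ketone A4, and hydrogenolysis over Pd/C in acid would then have to take C7 from C=O to CH2 while removing the benzyl ether.
- In favour: ynones are reactive dienophiles, the twofold symmetry of A2 removes any regiochemical question, and the bis(enol ether) ring should aromatise easily.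
- Where it is better: the arene substitution could be varied late from one ynone, whereas the chosen plan fixes the veratryl group in its first step.
- Where it is equal: neither key step can give a regioisomer.
- Against: the arene that is built can be bought as part of 1. The cycloaddition creates no stereocentre, so A1 must already hold C3 and C4 in enantiopure form. In A1, A3 and A4, C4 is alpha to a ketone and C3 alpha to the lactone carbonyl, so both centres can epimerise and sequential epimerisation would erode enantiopurity; in the chosen route C4 is never acidic. A1 is also a base-sensitive Michael acceptor, and A2 is an acid-sensitive diene.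
- Step economy: three operations follow the cycloaddition, and a stereocontrolled multi-step synthesis of A1 precedes it, against six steps in all for the chosen plan.

**Alternative 2:** The cut removes the carbonyl carbon. C2–C3 and C2–O1 are broken, leaving the homopropargylic alcohol A5, whose hydroxyl oxygen becomes O1 and whose alkyne carbon next to the stereocentre becomes C3.

- Forward key step: with PdCl2, PPh3, SnCl2 and CO, an alkoxycarbonyl complex of divalent palladium formed from the alcohol and CO adds syn across the alkyne. Protonolysis of the vinyl–palladium bond releases the (E)-arylidene lactone A6.
- In favour: the aryl alkyne can be attached by Sonogashira coupling, CO is the cheapest one-carbon unit, and the E geometry follows from the syn addition.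
- Where it is better: the carbonyl carbon is introduced at the correct oxidation level with full atom economy.
- Where it is equal: the plan is as convergent as the chosen one, and C4 of A5 and A6 is never acidic, so its configurational safety matches that of 7.
- Against: the key step creates neither stereocentre, so A5 needs its own enantioselective synthesis. C3 would be set afterwards by hydrogenation of the exocyclic alkene; hydrogen is expected to arrive on the face remote from the C4 substituent, which places the benzyl groups cis and calls for an extra base-mediated epimerisation at C3. Internal aryl alkynes are expected to be slower than terminal ones in this carbonylation, and pressurised CO and SnCl2 are needed.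
- Comparison: the chosen plan creates C4 catalytically from an achiral ketone and sets C3 trans directly, and is shorter.

**Alternative 3:** The cut is C2–C3 alone, made homolytically. The Se-phenyl selenocarbonate A7 carries the complete carbon skeleton, with an (E)-styrene in place of the bond between C3 and its benzylic carbon.

- Forward key step: (n-C4H9)3SnH and AIBN remove the phenylseleno group. The alkoxycarbonyl radical closes 5-exo-trig onto the styrene carbon that becomes C3, and the resulting benzylic radical is reduced by (n-C4H9)3SnH to give A8, which is the same compound as 11.
- In favour: the lactone ring and the C3 stereocentre arise in one step under neutral conditions, and benzylic stabilisation of the adduct radical should make ring closure fast relative to loss of CO2.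
- Where it is better: strong base and the labile bromide 9 are avoided, unlike step 5 of the chosen plan.
- Where it is equal: the endgame from A8 is identical.
- Against: the trans preference rests on a chair-like transition state with a modest energy difference and is expected to be less decisive than anti-alkylation of the rigid enolate 10. Stoichiometric tin, selenium and a phosgene equivalent are needed. Direct reduction of the acyl radical to a formate competes at high (n-C4H9)3SnH concentration. The key step again does not create C4, so A7 needs a separate enantioselective synthesis.
- Comparison: the key step is one operation from A7 to A8, but the route to A7 is longer than the three steps that lead to 7.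

Key step: step 3

## Assumptions

- 3-(Benzyloxy)-4-methoxybenzyl alcohol is taken as a purchasable catalogue compound, so the electrophile needs one step only.
- The sense of induction of the chiral acid for an arylmethyl-substituted cyclobutanone is taken as assignable only by trial; step 3 therefore specifies the catalyst antipode by its outcome.

## Route

**Step 1**
Reactants: 1 methyl eugenol (4-allyl-1,2-dimethoxybenzene); 2 trichloroacetyl chloride
Product: 4 2,2-dichloro-3-(3,4-dimethoxybenzyl)cyclobutan-1-one (racemic), via dichloroketene 3 (not isolated)
Conditions: Zn(Cu), POCl3, Et2O, reflux, slow addition of 2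
Reagents that add atoms: none
Why: Zinc removes two chlorines from 2 to release 3, whose electrophilic central carbon bonds to the terminal alkene carbon while the CCl2 carbon bonds to the internal one in a thermal ketene–alkene [2+2] cycloaddition; allylarenes are standard partners and POCl3 ties up ZnCl2 so that the electron-rich ring is not acylated. The new stereocentre forms racemic and ceases to be a stereocentre in step 2.

**Step 2**
Reactants: 4 2,2-dichloro-3-(3,4-dimethoxybenzyl)cyclobutan-1-one
Product: 5 3-(3,4-dimethoxybenzyl)cyclobutan-1-one
Conditions: Zn dust, AcOH, 25→60 °C
Reagents that add atoms: none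
Why: Reductive dehalogenation of an alpha,alpha-dichloroketone, each C–Cl bond being reduced by zinc through the enolate and protonated by AcOH; the ketone and the aryl ethers are inert, and the product is achiral.

**Step 3**
Reactants: 5 3-(3,4-dimethoxybenzyl)cyclobutan-1-one
Product: 7 (R)-4-(3,4-dimethoxybenzyl)dihydrofuran-2(3H)-one, via Criegee adduct 6 (not isolated)
Conditions: 3,3'-di(pyren-1-yl)-5,5',6,6',7,7',8,8'-octahydro-1,1'-bi-2-naphthyl hydrogen phosphate (10 mol %, antipode that gives R), 30% aq. H2O2 (1.5 equiv), CHCl3, −40 °C
Reagents that add atoms: hydrogen peroxide, OO
Why: The acid activates the strained ketone and H2O2 adds to give 6, which stays hydrogen-bonded to the bifunctional phosphoric acid (P=O accepting the peroxide O–H, P–OH donating to the hemiketal oxygen). The alpha-methylene held antiperiplanar to the O–O bond inside the chiral pocket then shifts from carbon to oxygen with loss of water and with retention at the migrating carbon. The closest known reaction type is the chiral Brønsted acid-catalysed asymmetric Baeyer–Villiger oxidation of prochiral 3-substituted cyclobutanones with aqueous H2O2, a desymmetrisation also known with chiral Lewis acid–peracid systems and with Baeyer–Villiger monooxygenases. The lactone ring arises by ring expansion from four to five members through a 1,2-shift of C5 from C2 to O1, not by cyclisation, and is driven by release of cyclobutanone strain. C4 is not touched and its configuration is set by the catalyst alone: migration of the pro-R methylene gives R, and the antipode that does this is identified in a preliminary run with both enantiomers of the acid. The only selectivity required is between enantiotopic groups, since both candidates are primary and constitutionally identical and no regioisomer can form. H2O2 under mild Brønsted acid at low temperature should not hydroxylate the veratryl ring, and the low temperature suppresses the uncatalysed background oxidation. Because the arene is one carbon removed from the ring, discrimination is expected to be weaker than for 3-aryl substrates, so the optical purity of 7 is to be checked by chiral HPLC before it is carried on.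

**Step 4**
Reactants: 8 3-(benzyloxy)-4-methoxybenzyl alcohol
Product: 9 3-(benzyloxy)-4-methoxybenzyl bromide
Conditions: PBr3 (0.4 equiv), CH2Cl2, 0 °C; used at once
Reagents that add atoms: phosphorus tribromide, BrP(Br)Br
Why: Conversion of a primary benzylic alcohol into the bromide through its phosphite ester and SN2 attack by bromide; at 0 °C and short contact time the benzyl aryl ether should survive, and 9 is not stored because electron-rich benzylic bromides are labile.

**Step 5**
Reactants: 7 (R)-4-(3,4-dimethoxybenzyl)dihydrofuran-2(3H)-one; 9 3-(benzyloxy)-4-methoxybenzyl bromide
Product: 11 (3R,4R)-3-[3-(benzyloxy)-4-methoxybenzyl]-4-(3,4-dimethoxybenzyl)dihydrofuran-2(3H)-one, via lithium enolate 10 (not isolated)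
Conditions: LiN(SiMe3)2 (1.05 equiv), THF, −78 °C; then 9, DMPU, −78→−30 °C
Reagents that add atoms: none
Why: Kinetic deprotonation at C3, the only acidic position, gives the planar enolate 10, which undergoes SN2 enolate alkylation by the benzylic bromide on the face opposite the C4 veratryl group, so that C3 becomes R and trans to C4. Trans is also the thermodynamically preferred arrangement, and C4 is not acidic and cannot be scrambled.

**Step 6**
Reactants: 11 (3R,4R)-3-[3-(benzyloxy)-4-methoxybenzyl]-4-(3,4-dimethoxybenzyl)dihydrofuran-2(3H)-one
Product: 12 prestegane A, (3R,4R)-4-(3,4-dimethoxybenzyl)-3-(3-hydroxy-4-methoxybenzyl)dihydrofuran-2(3H)-one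
Conditions: H2 (1 atm), 10% Pd/C, EtOAc, 25 °C
Reagents that add atoms: none
Why: Hydrogenolysis of a benzyl aryl ether over Pd/C under neutral conditions; the C5–O1 bond is not benzylic, the benzylic C–C bonds are inert, and without base C3 does not epimerise.

## Compound list

1 | methyl eugenol (4-allyl-1,2-dimethoxybenzene) | COc1ccc(CC=C)cc1OC | starting material
2 | trichloroacetyl chloride | O=C(Cl)C(Cl)(Cl)Cl | starting material
3 | dichloroketene (not isolated) | O=C=C(Cl)Cl | intermediate
4 | 2,2-dichloro-3-(3,4-dimethoxybenzyl)cyclobutan-1-one (racemic) | COc1ccc(CC2CC(=O)C2(Cl)Cl)cc1OC | intermediate
5 | 3-(3,4-dimethoxybenzyl)cyclobutan-1-one | COc1ccc(CC2CC(=O)C2)cc1OC | intermediate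
6 | 3-(3,4-dimethoxybenzyl)-1-hydroperoxycyclobutan-1-ol, Criegee adduct (not isolated) | COc1ccc(CC2CC(O)(OO)C2)cc1OC | intermediate
7 | (R)-4-(3,4-dimethoxybenzyl)dihydrofuran-2(3H)-one | O=C1OC[C@H](Cc2ccc(OC)c(OC)c2)C1 | intermediate
8 | 3-(benzyloxy)-4-methoxybenzyl alcohol | COc1ccc(CO)cc1OCc1ccccc1 | starting material
9 | 3-(benzyloxy)-4-methoxybenzyl bromide | COc1ccc(CBr)cc1OCc1ccccc1 | intermediate
10 | lithium (R)-4-(3,4-dimethoxybenzyl)-4,5-dihydrofuran-2-olate (not isolated) | [Li+].[O-]C1=C[C@@H](Cc2ccc(OC)c(OC)c2)CO1 | intermediate
11 | (3R,4R)-3-[3-(benzyloxy)-4-methoxybenzyl]-4-(3,4-dimethoxybenzyl)dihydrofuran-2(3H)-one | O=C1OC[C@H](Cc2ccc(OC)c(OC)c2)[C@H]1Cc1ccc(OC)c(OCc2ccccc2)c1 | intermediate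
12 | prestegane A | COc1ccc(C[C@H]2C(=O)OC[C@@H]2Cc2ccc(OC)c(OC)c2)cc1O | target

## Step count and risk

Total step count: 6. Longest linear sequence: 5 steps (steps 1, 2, 3, 5 and 6, from 1). Step 4 is a one-step side branch from 8.

**Step 3 (key step).** The most likely failure is insufficient discrimination between the two enantiotopic methylene groups, because the arene that the catalyst has to recognise is insulated from the ring by C7. A competing uncatalysed oxidation would erode the optical purity further. Changing the 3,3'-groups of the acid, or turning to Sc(OTf)3 with a chiral N,N'-dioxide and a peracid, or to a Baeyer–Villiger monooxygenase, would alter conditions only. If 11 or 12 prove crystalline, recrystallisation could also raise the optical purity.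

The fallback that changes the approach is a classical resolution. It sets out from 5 and comes back at 7.
- 5 is oxidised without chiral control (30% H2O2, AcOH, 0→25 °C) to racemic 4-(3,4-dimethoxybenzyl)dihydrofuran-2(3H)-one F1.
- AlMe3-mediated aminolysis with (S)-1-phenylethylamine opens F1 to two diastereomeric hydroxy amides: (R)-3-(3,4-dimethoxybenzyl)-4-hydroxy-N-[(S)-1-phenylethyl]butanamide F2 and (S)-3-(3,4-dimethoxybenzyl)-4-hydroxy-N-[(S)-1-phenylethyl]butanamide F3.
- These are separated by crystallisation or chromatography.
- F2 is heated with aqueous H2SO4 in dioxane, which relactonises it with release of the amine and gives 7.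
- Half of the material is lost as F3, which cannot be recycled because its stereocentre is not epimerisable.

**Step 1.** The most likely failure is electrophilic attack on the veratryl ring by 2 activated by ZnCl2, or self-condensation of 3 outrunning its addition to a non-activated terminal alkene.

The fallback is a keteniminium [2+2] cycloaddition. It sets out from 1 and comes back at 5, bypassing 4 and step 2.
- N,N-dimethylacetamide, Tf2O and 2,4,6-collidine in ClCH2CH2Cl generate N,N-dimethylketeniminium triflate F4.
- F4 adds to 1 with the same orientation to give 3-(3,4-dimethoxybenzyl)-N,N-dimethylcyclobutan-1-iminium triflate F5.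
- Hydrolysis with aqueous NaHCO3 gives 5 directly, without any chlorine.

**Step 5.** The most likely failures are proton exchange between 10 and the product (leading to double alkylation alongside recovered 7), decomposition of the labile bromide before it is consumed, and incomplete anti selectivity.

The fallback replaces SN2 alkylation by an aldol addition followed by reductive removal of the benzylic oxygen. It sets out from 7 and 8 and comes back at 12, bypassing 9 and 11.
- 8 is oxidised with MnO2 in CH2Cl2 to 3-(benzyloxy)-4-methoxybenzaldehyde F6.
- F6 is added at −78 °C to 10 (made from 7 with LiN(SiMe3)2 in THF), again anti to the C4 substituent. This gives (3S,4R)-3-{[3-(benzyloxy)-4-methoxyphenyl](hydroxy)methyl}-4-(3,4-dimethoxybenzyl)dihydrofuran-2(3H)-one F7 as a mixture of carbinol epimers. The ring substituents are trans as in 11; the 3S descriptor reflects only a change of CIP priorities.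
- Hydrogenation (H2, Pd/C, AcOH, trace HClO4) cleaves both the activated benzylic C–OH bond and the benzyl ether, giving 12.
- If dehydration followed by alkene hydrogenation intervenes and places some material cis, brief base equilibration at C3 should restore the trans arrangement, since C4 is fixed.

## Further compounds

F1 | step 3 | rac-4-(3,4-dimethoxybenzyl)dihydrofuran-2(3H)-one | O=C1OCC(Cc2ccc(OC)c(OC)c2)C1
F2 | step 3 | (R)-3-(3,4-dimethoxybenzyl)-4-hydroxy-N-[(S)-1-phenylethyl]butanamide | COc1ccc(C[C@@H](CO)CC(=O)N[C@@H](C)c2ccccc2)cc1OC
F3 | step 3 | (S)-3-(3,4-dimethoxybenzyl)-4-hydroxy-N-[(S)-1-phenylethyl]butanamide | COc1ccc(C[C@H](CO)CC(=O)N[C@@H](C)c2ccccc2)cc1OC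
F4 | step 1 | N,N-dimethylketeniminium triflate | C=C=[N+](C)C.[O-]S(=O)(=O)C(F)(F)F
F5 | step 1 | 3-(3,4-dimethoxybenzyl)-N,N-dimethylcyclobutan-1-iminium triflate | COc1ccc(CC2CC(=[N+](C)C)C2)cc1OC.[O-]S(=O)(=O)C(F)(F)F
F6 | step 5 | 3-(benzyloxy)-4-methoxybenzaldehyde | COc1ccc(C=O)cc1OCc1ccccc1
F7 | step 5 | (3S,4R)-3-{[3-(benzyloxy)-4-methoxyphenyl](hydroxy)methyl}-4-(3,4-dimethoxybenzyl)dihydrofuran-2(3H)-one (carbinol epimers) | O=C1OC[C@H](Cc2ccc(OC)c(OC)c2)[C@H]1C(O)c1ccc(OC)c(OCc2ccccc2)c1
A1 | alternative 1 | (3R,4R)-3-[3-(benzyloxy)-4-methoxybenzyl]-4-propioloyldihydrofuran-2(3H)-one | O=C1OC[C@H](C(=O)C#C)[C@H]1Cc1ccc(OC)c(OCc2ccccc2)c1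
A2 | alternative 1 | 2,3-dimethoxybuta-1,3-diene | C=C(OC)C(=C)OC
A3 | alternative 1 | (3R,4R)-3-[3-(benzyloxy)-4-methoxybenzyl]-4-(4,5-dimethoxycyclohexa-1,4-diene-1-carbonyl)dihydrofuran-2(3H)-one | O=C1OC[C@H](C(=O)C2=CCC(OC)=C(OC)C2)[C@H]1Cc1ccc(OC)c(OCc2ccccc2)c1
A4 | alternative 1 | (3R,4R)-3-[3-(benzyloxy)-4-methoxybenzyl]-4-(3,4-dimethoxybenzoyl)dihydrofuran-2(3H)-one | O=C1OC[C@H](C(=O)c2ccc(OC)c(OC)c2)[C@H]1Cc1ccc(OC)c(OCc2ccccc2)c1
A5 | alternative 2 | (R)-4-[3-(benzyloxy)-4-methoxyphenyl]-2-(3,4-dimethoxybenzyl)but-3-yn-1-ol | OC[C@H](Cc1ccc(OC)c(OC)c1)C#Cc1ccc(OC)c(OCc2ccccc2)c1
A6 | alternative 2 | (R,E)-3-[3-(benzyloxy)-4-methoxybenzylidene]-4-(3,4-dimethoxybenzyl)dihydrofuran-2(3H)-one | O=C1OC[C@H](Cc2ccc(OC)c(OC)c2)/C1=C\c1ccc(OC)c(OCc2ccccc2)c1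
A7 | alternative 3 | O-{(R,E)-4-[3-(benzyloxy)-4-methoxyphenyl]-2-(3,4-dimethoxybenzyl)but-3-en-1-yl} Se-phenyl selenocarbonate | O=C([Se]c1ccccc1)OC[C@H](Cc1ccc(OC)c(OC)c1)/C=C/c1ccc(OC)c(OCc2ccccc2)c1
A8 | alternative 3 | (3R,4R)-3-[3-(benzyloxy)-4-methoxybenzyl]-4-(3,4-dimethoxybenzyl)dihydrofuran-2(3H)-one (identical with 11) | O=C1OC[C@H](Cc2ccc(OC)c(OC)c2)[C@H]1Cc1ccc(OC)c(OCc2ccccc2)c1
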